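**Plan**

- Retrosynthesis first cuts the two C–Br bonds at C1' of the side chain. It then cuts the two ring bonds that hold one CBr carbon between the propyl-bearing carbon and the carbonyl, which turns the 4-pyranone into a 3-silyloxyfuran plus dibromocarbene.
- Enabling feature: with the pyranone numbered O1, C2 (side chain), C3, C4 (C=O), C5, C6, the brominated C3 lies between the enol-ether carbon C2 and the carbonyl C4. A dibromocarbene carbon inserted into the C=C bond of a cyclic silyl enol ether ends up in exactly this position. (The IUPAC names of 16–18 count the ring the other way, so this carbon is C5 there.)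
- Further back, the furan C5–Br bond is cut (ring lithiation), then the C4–Br bond, the O–C5 bond of a 3(2H)-furanone, and the acyl–alkynyl C–C bond.
- Forward: the chain is joined from ethyl 2-hydroxypentanoate and ethynylmagnesium bromide; the furanone ring is closed by O–C bond formation, brominated, silylated to the furan and brominated again; the furan is enlarged to the pyranone; the side chain is brominated twice.
- Stereochemistry: the target has no stereocentre. Racemic material is used, and the one centre carried through 1–9 is erased when the furan is formed in step 6.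

Key step: step 8

Remark on the chemistry: racemic ethyl 2-hydroxypentanoate is assumed as the purchased starting material, since its configuration has no bearing on the achiral target.

**Route**

Step 1
Reactants: 1 ethyl 2-hydroxypentanoate
Product: 2 ethyl 2-[(tert-butyldimethylsilyl)oxy]pentanoate
Conditions: TBSCl, imidazole, DMF, rt
Reagents that add atoms: tert-butyldimethylsilyl chloride (TBSCl), CC(C)(C)[Si](C)(C)Cl
Why: Imidazole-promoted O-silylation of a secondary alcohol; the silyl ether masks the hydroxyl against the magnesium reagents of steps 2 and 3.

Step 2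
Reactants: 2 ethyl 2-[(tert-butyldimethylsilyl)oxy]pentanoate
Product: 3 2-[(tert-butyldimethylsilyl)oxy]-N-methoxy-N-methylpentanamide
Conditions: MeNH(OMe)·HCl, i-PrMgCl, THF, −20 to 0 °C
Reagents that add atoms: N,O-dimethylhydroxylamine hydrochloride, CNOC.Cl
Why: Weinreb amide formation by aminolysis of the ester with the chloromagnesium amide of the hydroxylamine, a transformation that tolerates an α-silyloxy group.

Step 3
Reactants: 3 2-[(tert-butyldimethylsilyl)oxy]-N-methoxy-N-methylpentanamide; 4 ethynylmagnesium bromide
Product: 5 4-[(tert-butyldimethylsilyl)oxy]hept-1-yn-3-one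
Conditions: HC≡CMgBr, THF, 0 °C; quench into cold 1 M aq. HCl
Reagents that add atoms: none
Why: Weinreb ketone synthesis; the magnesium-chelated tetrahedral adduct should prevent a second addition, and the cold acidic quench protonates the released amine before it can add to the terminal ynone.

Step 4
Reactants: 5 4-[(tert-butyldimethylsilyl)oxy]hept-1-yn-3-one
Product: 8 2-propylfuran-3(2H)-one, via silyl enaminone 6 (not isolated), via hydroxy enaminone 7 (not isolated)
Conditions: Et2NH, EtOH, 0 °C to rt; then 3 M aq. HCl, THF, rt
Reagents that add atoms: none
Why: Amine-mediated cyclisation of an α'-oxygenated ynone: conjugate addition of diethylamine gives the β-amino enone, acid removes the silyl ether, and the freed hydroxyl attacks the iminium tautomer (5-exo-trig) and expels the amine to give the 3(2H)-furanone.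

Step 5
Reactants: 8 2-propylfuran-3(2H)-one
Product: 9 4-bromo-2-propylfuran-3(2H)-one
Conditions: NBS (1.05 equiv), CH2Cl2, 0 °C, dark
Reagents that add atoms: N-bromosuccinimide, O=C1CCC(=O)N1Br
Why: Electrophilic α-bromination of a vinylogous ester; C4 is the nucleophilic β-carbon of the ring enol ether, so bromonium transfer there followed by loss of the C4 proton restores the conjugated system.

Step 6
Reactants: 9 4-bromo-2-propylfuran-3(2H)-one
Product: 10 tert-butyl[(4-bromo-2-propylfuran-3-yl)oxy]dimethylsilane
Conditions: TBSOTf, Et3N, CH2Cl2, 0 °C
Reagents that add atoms: tert-butyldimethylsilyl trifluoromethanesulfonate (TBSOTf), CC(C)(C)[Si](C)(C)OS(=O)(=O)C(F)(F)F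
Why: Soft enolisation with O-silylation; removal of the C2 proton from the O-silylated ketone gives the aromatic 3-silyloxyfuran, which drives the enolisation towards C2 and removes the stereocentre.

Step 7
Reactants: 10 tert-butyl[(4-bromo-2-propylfuran-3-yl)oxy]dimethylsilane
Product: 12 tert-butyl[(4,5-dibromo-2-propylfuran-3-yl)oxy]dimethylsilane, via lithiofuran 11 (not isolated)
Conditions: LiN(i-Pr)2, THF, −78 °C; then BrCCl2CCl2Br, −78 to 0 °C
Reagents that add atoms: 1,2-dibromo-1,1,2,2-tetrachloroethane, BrC(Cl)(Cl)C(Cl)(Cl)Br
Why: Directed ring lithiation and electrophilic bromination; the only ring hydrogen sits next to the ring oxygen and ortho to bromine, the site at which 3-bromofurans are deprotonated by lithium amides, and an amide base avoids bromine–lithium exchange.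

Step 8
Reactants: 12 tert-butyl[(4,5-dibromo-2-propylfuran-3-yl)oxy]dimethylsilane; 13 bromoform
Product: 16 2,3,5-tribromo-6-propyl-4H-pyran-4-one, via dibromocyclopropane 14 (not isolated), via silyloxypyrylium bromide 15 (not isolated)
Conditions: CHBr3, KOt-Bu (slight excess, added in portions), pentane, −20 °C to rt
Reagents that add atoms: none
Why: Proposed new method: tert-butoxide converts bromoform into singlet dibromocarbene, which should add in a concerted [2+1] step to the C2=C3 bond of furan 12 to give cyclopropane 14; the endo bromide then ionises as the fusion bond opens by disrotatory cyclopropyl-to-allyl electrocyclic opening to give 4-silyloxypyrylium bromide 15, and bromide removes the silyl group to release pyranone 16. The closest known reaction types are the dihalocarbene one-carbon ring expansion of cyclic silyl enol ethers to 2-halo-2-cycloalkenones and the Ciamician–Dennstedt enlargement of pyrroles and indoles; the new element is its use on a furan to deliver a 4-pyranone. The six-membered ring is closed by ring enlargement, the carbene carbon being inserted between former furan C2 and C3, so both new skeletal bonds come from the [2+1] addition and no chain cyclisation is involved. No stereocentre results, because the two cis-fused bridgehead centres of 14 vanish on opening. The step needs site selectivity between the two furan double bonds, and the substrate should secure it: C4=C5 carries two electron-withdrawing, bulky bromines, whereas C2=C3 is activated by the silyloxy group, the propyl group and O1. The gain of pyrylium and pyranone aromaticity drives the opening, and the electron-poor product should not take up a second carbene.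

Step 9
Reactants: 16 2,3,5-tribromo-6-propyl-4H-pyran-4-one
Product: 18 2,3,5-tribromo-6-(1,1-dibromopropyl)-4H-pyran-4-one, via monobromide 17 (not isolated)
Conditions: NBS (2.5 equiv), AIBN (cat.), PhCF3, reflux, visible-light lamp
Reagents that add atoms: N-bromosuccinimide, O=C1CCC(=O)N1Br
Why: Wohl–Ziegler radical bromination; C1' is the only sp3 carbon conjugated to the pyranone, its radical is delocalised into the ring enone, and the first bromine stabilises the second radical at the same carbon, so both substitutions should occur there while C2' and C3' stay untouched.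

**Compound list**

1 | ethyl 2-hydroxypentanoate (racemic) | CCCC(O)C(=O)OCC | starting material
2 | ethyl 2-[(tert-butyldimethylsilyl)oxy]pentanoate (racemic) | CCCC(O[Si](C)(C)C(C)(C)C)C(=O)OCC | intermediate
3 | 2-[(tert-butyldimethylsilyl)oxy]-N-methoxy-N-methylpentanamide (racemic) | CCCC(O[Si](C)(C)C(C)(C)C)C(=O)N(C)OC | intermediate
4 | ethynylmagnesium bromide | C#C[Mg]Br | starting material
5 | 4-[(tert-butyldimethylsilyl)oxy]hept-1-yn-3-one (racemic) | CCCC(O[Si](C)(C)C(C)(C)C)C(=O)C#C | intermediate
6 | (E)-4-[(tert-butyldimethylsilyl)oxy]-1-(diethylamino)hept-1-en-3-one (racemic) | CCCC(O[Si](C)(C)C(C)(C)C)C(=O)/C=C/N(CC)CC | intermediate (not isolated)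
7 | (E)-1-(diethylamino)-4-hydroxyhept-1-en-3-one (racemic) | CCCC(O)C(=O)/C=C/N(CC)CC | intermediate (not isolated)
8 | 2-propylfuran-3(2H)-one (racemic) | CCCC1OC=CC1=O | intermediate
9 | 4-bromo-2-propylfuran-3(2H)-one (racemic) | CCCC1OC=C(Br)C1=O | intermediate
10 | tert-butyl[(4-bromo-2-propylfuran-3-yl)oxy]dimethylsilane | CCCc1occ(Br)c1O[Si](C)(C)C(C)(C)C | intermediate
11 | {3-bromo-4-[(tert-butyldimethylsilyl)oxy]-5-propylfuran-2-yl}lithium | CCCc1oc([Li])c(Br)c1O[Si](C)(C)C(C)(C)C | intermediate (not isolated)
12 | tert-butyl[(4,5-dibromo-2-propylfuran-3-yl)oxy]dimethylsilane | CCCc1oc(Br)c(Br)c1O[Si](C)(C)C(C)(C)C | intermediate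
13 | bromoform | BrC(Br)Br | starting material
14 | tert-butyl[(3,4,6,6-tetrabromo-1-propyl-2-oxabicyclo[3.1.0]hex-3-en-5-yl)oxy]dimethylsilane (racemic, cis-fused) | CCCC12OC(Br)=C(Br)C1(O[Si](C)(C)C(C)(C)C)C2(Br)Br | intermediate (not isolated)
15 | 2,3,5-tribromo-4-[(tert-butyldimethylsilyl)oxy]-6-propylpyrylium bromide | CCCc1[o+]c(Br)c(Br)c(O[Si](C)(C)C(C)(C)C)c1Br.[Br-] | intermediate (not isolated)
16 | 2,3,5-tribromo-6-propyl-4H-pyran-4-one | CCCc1oc(Br)c(Br)c(=O)c1Br | intermediate
17 | 2,3,5-tribromo-6-(1-bromopropyl)-4H-pyran-4-one (racemic) | CCC(Br)c1oc(Br)c(Br)c(=O)c1Br | intermediate (not isolated)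
18 | 2,3,5-tribromo-6-(1,1-dibromopropyl)-4H-pyran-4-one | CCC(Br)(Br)c1oc(Br)c(Br)c(=O)c1Br | target

**Step count**

Total steps: 9. Longest linear sequence: 9 steps (1 to 18); 4 and 13 enter as purchased building blocks.

**Steps most likely to fail**

Step 8 (proposed new method). The carbene may fail to add to the aromatic, bromine-deactivated furan. The alkoxide may also cleave the silyl enol ether before addition, or displace the bromide next to the ring oxygen of the product.

Fallback, by known chemistry, with the ring built by cyclisation instead of enlargement: it sets out from ethynylmagnesium bromide 4 and comes back to the route at 16.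
- Addition of 4 to hex-2-ynal in THF at 0 °C should give nona-1,4-diyn-3-ol F1.
- MnO2 in CH2Cl2 should oxidise it to nona-1,4-diyn-3-one F2.
- Acid-promoted hydrative cyclisation of this skipped diynone (TfOH, H2O, heat) should give 2-propyl-4H-pyran-4-one F3.
- Br2 with pyridine in CH2Cl2 should brominate both carbons flanking the carbonyl to give 3,5-dibromo-2-propyl-4H-pyran-4-one F4.
- Kinetic magnesiation of the last ring C–H, flanked by O1 and bromine, with TMPMgCl·LiCl in THF at −78 °C should give (3,5-dibromo-4-oxo-6-propyl-4H-pyran-2-yl)magnesium chloride F5. Short contact time is needed so that the side-chain methylene is not deprotonated instead.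
- Trapping with BrCCl2CCl2Br should then deliver 16.

Step 9. Hydrogen abstraction at the crowded, electron-poor C1' position may stall after the first bromine, or the monobromide may lose HBr towards a propenyl side chain under prolonged heating.

Fallback, ionic instead of radical: it sets out from 16 and comes back at 18.
- Deprotonation of the side-chain methylene with LiN(SiMe3)2 in THF at −78 °C, the usual vinylogous enolisation of 2-alkyl-4-pyranones, should give lithium 2,3,5-tribromo-6-propylidene-6H-pyran-4-olate F6.
- BrCCl2CCl2Br should brominate it at the exocyclic carbon to give monobromide 17, isolated this time.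
- A second deprotonation under the same conditions should give lithium 2,3,5-tribromo-6-(1-bromopropylidene)-6H-pyran-4-olate F7, and a second bromine transfer should give 18.

Step 5. Bromination may stray to C2 through the 3-hydroxyfuran tautomer, or run on to polybromination, and the sensitive furanone may degrade.

Fallback, with the bromine placed before the ring is closed: it sets out from silyl enaminone 6, isolated after the diethylamine addition to 5, and comes back at 9.
- NBS in CH2Cl2 at 0 °C should brominate the nucleophilic α-carbon of the enaminone to give 2-bromo-4-[(tert-butyldimethylsilyl)oxy]-1-(diethylamino)hept-1-en-3-one F8.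
- Aqueous HCl in THF should remove the silyl group to give 2-bromo-1-(diethylamino)-4-hydroxyhept-1-en-3-one F9, which should close with loss of diethylamine to 9.

**Further compounds**

F1 | step 8 | nona-1,4-diyn-3-ol (racemic) | C#CC(O)C#CCCC
F2 | step 8 | nona-1,4-diyn-3-one | C#CC(=O)C#CCCC
F3 | step 8 | 2-propyl-4H-pyran-4-one | CCCc1cc(=O)cco1
F4 | step 8 | 3,5-dibromo-2-propyl-4H-pyran-4-one | CCCc1occ(Br)c(=O)c1Br
F5 | step 8 | (3,5-dibromo-4-oxo-6-propyl-4H-pyran-2-yl)magnesium chloride | CCCc1oc([Mg]Cl)c(Br)c(=O)c1Br
F6 | step 9 | lithium 2,3,5-tribromo-6-propylidene-6H-pyran-4-olate | CCC=C1OC(Br)=C(Br)C(O[Li])=C1Br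
F7 | step 9 | lithium 2,3,5-tribromo-6-(1-bromopropylidene)-6H-pyran-4-olate | CCC(Br)=C1OC(Br)=C(Br)C(O[Li])=C1Br
F8 | step 5 | 2-bromo-4-[(tert-butyldimethylsilyl)oxy]-1-(diethylamino)hept-1-en-3-one (racemic) | CCCC(O[Si](C)(C)C(C)(C)C)C(=O)C(Br)=CN(CC)CC
F9 | step 5 | 2-bromo-1-(diethylamino)-4-hydroxyhept-1-en-3-one (racemic) | CCCC(O)C(=O)C(Br)=CN(CC)CC
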